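## Retrosynthetic overview
- The target comes from a bicyclo[3.2.1]oct-3-ene-2,8-dione by two hydride deliveries: conjugate reduction of the 3-methoxy-enone, then reduction of the C2 ketone. That enedione already holds every carbon and four of the six stereocentres.
- The enedione comes from one cationic [5+2] event that mirrors the proposed coupling of an oxidised allylphenol with a propenylbenzene. 6-Allyl-2,3,4-trimethoxyphenol is oxidised by two electrons to its phenoxenium (oxypentadienyl) cation and joined to isoelemicin.
- Ring order: the arene becomes the six-membered ring. Bond C5–C6 forms first. Bond C1–C7 then closes the cyclopentanone and the seven-membered ring together, so the bicycle appears in one flask.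
- Stereochemical relay: the (Z)-alkene is used, not the (E)-alkene. Aryl-endo approach then also places the methyl endo (anti to allyl), and closure trans to methyl leaves the aryl exo. A chiral counter-anion selects the face of the flat cation.
- The phenol comes from 2,3,4-trimethoxyphenol by O-allylation and Claisen rearrangement. (Z)-Isoelemicin comes from 3,4,5-trimethoxybenzaldehyde by a Wittig reaction.

Convention: at C6/C7, exo means on the side of the C8 carbonyl bridge and endo means on the side of the C2–C4 bridge.

The hand of the catalyst in step 4 that gives the enantiomer drawn is fixed in a first screen.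

## Route

Step 1
Reactants: 1 2,3,4-trimethoxyphenol; 2 allyl bromide
Product: 3 1,2,3-trimethoxy-4-(prop-2-enyloxy)benzene
Conditions: K2CO3, acetone, reflux
Reagents that add atoms: none
Why: Williamson ether synthesis (SN2 of the phenoxide on allyl bromide), with no stereocentre formed.

Step 2
Reactants: 3 1,2,3-trimethoxy-4-(prop-2-enyloxy)benzene
Product: 4 2,3,4-trimethoxy-6-(prop-2-enyl)phenol
Conditions: N,N-diethylaniline, 200 °C, Ar
Reagents that add atoms: none
Why: Aromatic Claisen rearrangement, in which C6 is the only free ortho position and migration to the methoxy-bearing ortho carbon cannot rearomatise and reverts, so one regioisomer forms and no stereocentre is created.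

Step 3
Reactants: 5 3,4,5-trimethoxybenzaldehyde; 6 ethyltriphenylphosphonium bromide
Product: 8 (Z)-isoelemicin [1,2,3-trimethoxy-5-[(1Z)-prop-1-enyl]benzene], via ethylidene ylide 7 (not isolated)
Conditions: KHMDS, THF, 0 °C; then 5, −78 °C → rt; AgNO3–SiO2 chromatography
Reagents that add atoms: none
Why: Salt-free Wittig olefination with a non-stabilised ylide goes through the kinetic cis-oxaphosphetane and gives mainly the Z alkene (about 9:1), and the residual E isomer is removed because it would feed the wrong diastereomer series in step 4.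

Step 4
Reactants: 4 2,3,4-trimethoxy-6-(prop-2-enyl)phenol; 8 (Z)-isoelemicin
Product: 11 (1S,5R,6S,7R)-1,3-dimethoxy-6-methyl-5-(prop-2-enyl)-7-(3,4,5-trimethoxyphenyl)bicyclo[3.2.1]oct-3-ene-2,8-dione, via quinone monoketal 9 (not isolated), via bicyclic dimethyl ketal 10 (not isolated)
Conditions: (a) PhI(OAc)2 (1.0 equiv), MeOH, 0 °C; evaporate, PhMe azeotrope; (b) 8 (1.2 equiv), IDPi acid (imidodiphosphorimidate from two 3,3'-diaryl-BINOL units, P=NTf groups; 5 mol %) of the enantiomeric series that gives the (1S,5R,6S,7R) adduct, CH2Cl2–PhMe, −78 → −30 °C; (c) H2O–THF, −30 → 0 °C, then Et3N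
Reagents that add atoms: methanol, CO; water, O
Why: Proposed new method: PhI(OAc)2/MeOH dearomatises 4 to the achiral ketal 9 (standard phenol oxidation), and the strong confined acid ionises 9 to the 2-allyl-4,5,6-trimethoxyphenoxenium (oxypentadienyl) cation held as a contact ion pair, so that only one face is open; the CHMe carbon of 8 attacks the allyl-bearing terminus with the aryl ring stacked over the cation (endo), which for a Z alkene also puts the methyl endo, anti to allyl, and fixes C5 and C6; the benzylic cation then closes on the methoxy-bearing terminus from the aryl-exo rotamer trans to methyl, which fixes C1 and C7; closure stays reversible while C2 is at the oxocarbenium/ketal level, so strained cis or O-closed products re-ionise and drain into this adduct; the released MeOH caps the oxocarbenium as 10 and returns the proton, and water then gives 11; the closest known reaction types are the racemic acid-promoted quinone-monoketal/propenylbenzene [5+2] cycloaddition (E alkenes give the 6-exo-methyl-7-endo-aryl series) and asymmetric counteranion-directed catalysis of oxocarbenium ions.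

Step 5
Reactants: 11 (1S,5R,6S,7R)-enedione
Product: 12 (1S,3R,5S,6S,7R)-1,3-dimethoxy-6-methyl-5-(prop-2-enyl)-7-(3,4,5-trimethoxyphenyl)bicyclo[3.2.1]octane-2,8-dione
Conditions: Cu(OAc)2·H2O (5 mol %), 1,2-(Ph2P)2C6H4 (5 mol %), (EtO)2MeSiH, t-BuOH, PhMe, rt; SiO2 plug; DBU (0.2 equiv), CH2Cl2, rt
Reagents that add atoms: none
Why: Copper hydride (Stryker-type) conjugate reduction delivers soft hydride only to the enone β-carbon C4 and leaves the terminal alkene and the doubly neopentyl C8 ketone alone, while C3 is set thermodynamically by DBU epimerisation because an axial 3-OMe would collide with the 6-endo-methyl and the equatorial (3R) epimer remains.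

Step 6
Reactants: 12 (1S,3R,5S,6S,7R)-dione
Product: 13 (1R,2R,3R,5S,6S,7R)-2-hydroxy-1,3-dimethoxy-6-methyl-5-(prop-2-enyl)-7-(3,4,5-trimethoxyphenyl)bicyclo[3.2.1]octan-8-one
Conditions: L-Selectride (1.2 equiv), THF, −78 °C; pH 7 buffer, 30% H2O2, 0 °C
Reagents that add atoms: none
Why: Sterically controlled trialkylborohydride ketone reduction, in which the bulky hydride avoids the axial path (blocked by the C8 carbonyl oxygen and H-4ax) and enters equatorially from the endo face, where only H-7 stands because the aryl is exo; this gives the axial 2-OH cis to 3-OMe, as with 2-alkoxycyclohexanones and 4,4-dimethyl-3-ketones, and the C8 ketone between two quaternary carbons, screened by the exo aryl, is not reached.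

## Compound list
1 | 2,3,4-trimethoxyphenol | COc1ccc(O)c(OC)c1OC | starting material
2 | allyl bromide (3-bromoprop-1-ene) | C=CCBr | starting material
3 | 1,2,3-trimethoxy-4-(prop-2-enyloxy)benzene | C=CCOc1ccc(OC)c(OC)c1OC | intermediate
4 | 2,3,4-trimethoxy-6-(prop-2-enyl)phenol | C=CCc1cc(OC)c(OC)c(OC)c1O | intermediate
5 | 3,4,5-trimethoxybenzaldehyde | COc1cc(C=O)cc(OC)c1OC | starting material
6 | ethyltriphenylphosphonium bromide | CC[P+](c1ccccc1)(c1ccccc1)c1ccccc1.[Br-] | starting material
7 | ethylidenetriphenylphosphorane (ethylidene ylide) | CC=P(c1ccccc1)(c1ccccc1)c1ccccc1 | intermediate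
8 | (Z)-isoelemicin, 1,2,3-trimethoxy-5-[(1Z)-prop-1-enyl]benzene | C/C=C\c1cc(OC)c(OC)c(OC)c1 | intermediate
9 | 2,3,4,4-tetramethoxy-6-(prop-2-enyl)cyclohexa-2,5-dien-1-one (quinone monoketal) | C=CCC1=CC(OC)(OC)C(OC)=C(OC)C1=O | intermediate
10 | (1S,5R,6S,7R)-1,2,2,3-tetramethoxy-6-methyl-5-(prop-2-enyl)-7-(3,4,5-trimethoxyphenyl)bicyclo[3.2.1]oct-3-en-8-one (6-endo-methyl, 7-exo-aryl) | C=CC[C@@]12C=C(OC)C(OC)(OC)[C@@](OC)(C1=O)[C@@H](c1cc(OC)c(OC)c(OC)c1)[C@@H]2C | intermediate
11 | (1S,5R,6S,7R)-1,3-dimethoxy-6-methyl-5-(prop-2-enyl)-7-(3,4,5-trimethoxyphenyl)bicyclo[3.2.1]oct-3-ene-2,8-dione (6-endo-methyl, 7-exo-aryl) | C=CC[C@@]12C=C(OC)C(=O)[C@@](OC)(C1=O)[C@@H](c1cc(OC)c(OC)c(OC)c1)[C@@H]2C | intermediate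
12 | (1S,3R,5S,6S,7R)-1,3-dimethoxy-6-methyl-5-(prop-2-enyl)-7-(3,4,5-trimethoxyphenyl)bicyclo[3.2.1]octane-2,8-dione (3-OMe equatorial) | C=CC[C@@]12C[C@@H](OC)C(=O)[C@@](OC)(C1=O)[C@@H](c1cc(OC)c(OC)c(OC)c1)[C@@H]2C | intermediate
13 | (1R,2R,3R,5S,6S,7R)-2-hydroxy-1,3-dimethoxy-6-methyl-5-(prop-2-enyl)-7-(3,4,5-trimethoxyphenyl)bicyclo[3.2.1]octan-8-one (2-OH axial, syn to C8=O) | C=CC[C@@]12C[C@@H](OC)[C@@H](O)[C@@](OC)(C1=O)[C@@H](c1cc(OC)c(OC)c(OC)c1)[C@@H]2C | target

## Step count and risks
Total step count: 6.
Longest linear sequence: 5 (steps 1, 2, 4, 5, 6).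

**Step 4 is the most likely to fail.**
- The ion pair may give low ee.
- The Z alkene may leak to E through reversible addition or protonation, which feeds the 6-exo-methyl-7-endo-aryl series.
- The benzylic cation may close on the carbonyl oxygen or, on long exposure to acid, on the allyl group.

The fallback sets out from 4 and 8 and comes back at 11. Face control by a catalyst is given up and replaced by resolution. Compound 4 is oxidised as in stage (a), but 9 is isolated (NaHCO3 wash, short alumina plug). It is then combined with 8 and TMSOTf in 3 M LiClO4–EtOAc at −40 °C. In this medium the free, long-lived cations can rotate and close on carbon. Aqueous work-up gives the racemate, that is 11 together with its mirror image, the (1R,5S,6R,7S)-enedione F1. Preparative SFC on an amylose-type chiral phase delivers 11 for step 5.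

**Step 6 is the second risk.** The exo face of the C2 ketone is intrinsically the more open one, so the equatorial alcohol may dominate, and some attack at C8 is possible.

The fallback sets out from 12 and comes back at 13. It uses the exo-face preference instead of fighting it.
- LiAlH(Ot-Bu)3 in THF at −40 °C adds hydride from the exo face and gives the equatorial (2S)-alcohol F2.
- Tf2O and pyridine in CH2Cl2 at −20 °C convert it into the (2S)-triflate F3.
- Bu4NNO2 in toluene at rt to 50 °C displaces the triflate from the open exo side with inversion (Lattrell–Dax type). This gives the (2R)-nitrite ester F4, which hydrolyses on aqueous work-up to 13.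

**Step 5 is the third risk.**
- The α-methoxy enone is electron-rich and its β-carbon is neopentyl, so hydride transfer may be slow.
- Competing 1,2-reduction is possible.
- The C3 equilibrium may be less one-sided than expected.

The fallback sets out from 11 and comes back at 12. Hydride is replaced by a soft heteroatom nucleophile followed by radical cleavage. PhSeSePh/NaBH4 in EtOH–AcOH at 0 °C adds phenylselenolate to C4 from the exo face and gives the 4-phenylselanyl dione F5. Bu3SnH and AIBN in benzene at 80 °C then exchange selenium for hydrogen. Cyclisation of the C4 radical onto the allyl group would be 4-exo or 5-endo, and both are disfavoured. The DBU equilibration of step 5 then gives 12.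

## Further compounds
F1 | step 4 | (1R,5S,6R,7S)-1,3-dimethoxy-6-methyl-5-(prop-2-enyl)-7-(3,4,5-trimethoxyphenyl)bicyclo[3.2.1]oct-3-ene-2,8-dione (mirror image of 11) | C=CC[C@]12C=C(OC)C(=O)[C@](OC)(C1=O)[C@H](c1cc(OC)c(OC)c(OC)c1)[C@H]2C
F2 | step 6 | (1R,2S,3R,5S,6S,7R)-2-hydroxy-1,3-dimethoxy-6-methyl-5-(prop-2-enyl)-7-(3,4,5-trimethoxyphenyl)bicyclo[3.2.1]octan-8-one (2-OH equatorial) | C=CC[C@@]12C[C@@H](OC)[C@H](O)[C@@](OC)(C1=O)[C@@H](c1cc(OC)c(OC)c(OC)c1)[C@@H]2C
F3 | step 6 | (1R,2S,3R,5S,6S,7R)-1,3-dimethoxy-6-methyl-8-oxo-5-(prop-2-enyl)-7-(3,4,5-trimethoxyphenyl)bicyclo[3.2.1]octan-2-yl trifluoromethanesulfonate | C=CC[C@@]12C[C@@H](OC)[C@H](OS(=O)(=O)C(F)(F)F)[C@@](OC)(C1=O)[C@@H](c1cc(OC)c(OC)c(OC)c1)[C@@H]2C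
F4 | step 6 | (1R,2R,3R,5S,6S,7R)-1,3-dimethoxy-6-methyl-8-oxo-5-(prop-2-enyl)-7-(3,4,5-trimethoxyphenyl)bicyclo[3.2.1]octan-2-yl nitrite | C=CC[C@@]12C[C@@H](OC)[C@@H](ON=O)[C@@](OC)(C1=O)[C@@H](c1cc(OC)c(OC)c(OC)c1)[C@@H]2C
F5 | step 5 | (1S,3S,4R,5S,6S,7R)-1,3-dimethoxy-6-methyl-4-(phenylselanyl)-5-(prop-2-enyl)-7-(3,4,5-trimethoxyphenyl)bicyclo[3.2.1]octane-2,8-dione (SePh axial, syn to C8) | C=CC[C@@]12[C@@H]([Se]c3ccccc3)[C@@H](OC)C(=O)[C@@](OC)(C1=O)[C@@H](c1cc(OC)c(OC)c(OC)c1)[C@@H]2C
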